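**Retrosynthetic overview**

1. Feature: in ring B (C5–C10) the quaternary carbons C5 and C9 and the tertiary carbinol C8 surround a trans C6/C7 diol. The two most congested bonds, C5–C10 and C8–C9, flank that diol, and the C5–C8 chain with its two oxygens is L-tartaric acid.
2. Endgame: butenolide ⇒ 3-alkylfuran (singlet oxygen, then hydride); C12–C13 ⇒ C11/C12 epoxide + 3-furyllithium; C4=C18 ⇒ C4 ketone ⇒ dioxolane; esters installed on the 1,11-diol first, then on the 6,7-diol.
3. Key disconnection: decalin aldehyde 21 ⇒ acyclic keto enal 18. Ring A forms first (C5–C10, radical 6-exo closure after hydrogen-atom transfer to C19), ring B second (C8–C9, aldol of the C9 enolate onto the C8 ketone); the butenolide ring is made last from the furan.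
4. 18 ⇒ Wittig at C9=C10 on an α-silyloxy aldehyde; C4–C5 by acylation of a lithiated dithiane with the tartrate bis-Weinreb amide, then methylenation (C19) and dithiane-to-dioxolane exchange; C3–C4 by dithiane alkylation; C1 from (S)-butane-1,2,4-triol acetonide.

Key step: step 13

Remark: clerodane numbering is used throughout; β is the face of the C19 methyl group and α the face of H10 (ring A drawn left, C10 above C5). The target is taken as the (1S,5S,6S,7R,8S,9R,10R,11R) isomer encoded in the SMILES. In SMILES the Tebbe reagent is drawn with the chloride on titanium (the Cl→Al bridge is not drawn) and the cyclopentadienyl ligands as η1 groups.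

**Route**

Step 1
Reactants: 1 dimethyl (4R,5R)-2,2-dimethyl-1,3-dioxolane-4,5-dicarboxylate
Product: 2 (4R,5R)-N4,N5-dimethoxy-N4,N5,2,2-tetramethyl-1,3-dioxolane-4,5-dicarboxamide
Conditions: MeNH(OMe)·HCl, iPrMgCl, THF, −20 → 0 °C
Reagents that add atoms: N,O-dimethylhydroxylamine hydrochloride, CNOC.Cl
Why: Aminolysis of both esters by the magnesium amide (Weinreb amide formation); the trans-acetonide stereocentres are not enolised, so (4R,5R) is retained.

Step 2
Reactants: 3 2-[(4S)-2,2-dimethyl-1,3-dioxolan-4-yl]ethanol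
Product: 4 (4S)-4-(2-iodoethyl)-2,2-dimethyl-1,3-dioxolane
Conditions: I2, PPh3, imidazole, CH2Cl2, 0 °C → rt
Reagents that add atoms: iodine, II
Why: Appel iodination of the primary alcohol; the stereocentre (future C1) is remote and untouched.

Step 3
Reactants: 5 1,3-dithiane; 4 (4S)-4-(2-iodoethyl)-2,2-dimethyl-1,3-dioxolane
Product: 7 2-{2-[(4S)-2,2-dimethyl-1,3-dioxolan-4-yl]ethyl}-1,3-dithiane, via 2-lithio-1,3-dithiane 6 (not isolated)
Conditions: n-BuLi, THF, −30 °C; then 4, −78 °C → rt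
Reagents that add atoms: none
Why: Corey–Seebach alkylation: the C2-lithiated dithiane displaces the unhindered primary iodide (SN2) and forms C3–C4.

Step 4
Reactants: 7 2-{2-[(4S)-2,2-dimethyl-1,3-dioxolan-4-yl]ethyl}-1,3-dithiane
Product: 8 (2S)-4-(1,3-dithian-2-yl)butane-1,2-diol
Conditions: 1 M HCl, THF, rt
Reagents that add atoms: none
Why: Acid hydrolysis of the terminal acetonide, to which the dithiane is inert, frees the 1,2-diol (O1 and the oxygen on C10).

Step 5
Reactants: 8 (2S)-4-(1,3-dithian-2-yl)butane-1,2-diol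
Product: 9 2-[(3S)-3,4-bis(tert-butyldimethylsilyloxy)butyl]-1,3-dithiane
Conditions: TBSCl, imidazole, DMF, rt
Reagents that add atoms: tert-butyldimethylsilyl chloride, CC(C)(C)[Si](C)(C)Cl
Why: Exhaustive silylation of the diol; the primary and secondary silyl ethers are told apart later by their different rates of cleavage.

Step 6
Reactants: 9 2-[(3S)-3,4-bis(tert-butyldimethylsilyloxy)butyl]-1,3-dithiane; 2 (4R,5R)-N4,N5-dimethoxy-N4,N5,2,2-tetramethyl-1,3-dioxolane-4,5-dicarboxamide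
Product: 11 (4R,5R)-5-({2-[(3S)-3,4-bis(tert-butyldimethylsilyloxy)butyl]-1,3-dithian-2-yl}carbonyl)-N-methoxy-N,2,2-trimethyl-1,3-dioxolane-4-carboxamide, via C2-lithiated dithiane 10 (not isolated)
Conditions: n-BuLi, THF, −30 °C; then added to 2 (excess), THF, −78 °C; aq. NH4Cl
Reagents that add atoms: none
Why: Corey–Seebach acylation forming C4–C5: the lithiated dithiane adds once to the bis-Weinreb amide because the N,O-chelated tetrahedral adduct does not collapse before work-up and shields the second amide; C6 and C7 come unchanged from tartrate.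

Step 7
Reactants: 11 (4R,5R)-5-({2-[(3S)-3,4-bis(tert-butyldimethylsilyloxy)butyl]-1,3-dithian-2-yl}carbonyl)-N-methoxy-N,2,2-trimethyl-1,3-dioxolane-4-carboxamide
Product: 12 (4R,5S)-5-(1-{2-[(3S)-3,4-bis(tert-butyldimethylsilyloxy)butyl]-1,3-dithian-2-yl}ethenyl)-N-methoxy-N,2,2-trimethyl-1,3-dioxolane-4-carboxamide
Conditions: Tebbe reagent Cp2Ti(μ-CH2)(μ-Cl)AlMe2, pyridine, THF/toluene, −40 → 0 °C
Reagents that add atoms: Tebbe reagent Cp2Ti(μ-CH2)(μ-Cl)AlMe2, C[Al](C)C[Ti](Cl)(C1C=CC=C1)C1C=CC=C1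
Why: Tebbe methylenation is non-basic, so the enolisable α-alkoxy C5 ketone becomes the C5=C19 alkene without β-elimination of the acetonide, and the ketone reacts faster than the Weinreb amide.

Step 8
Reactants: 12 (4R,5S)-5-(1-{2-[(3S)-3,4-bis(tert-butyldimethylsilyloxy)butyl]-1,3-dithian-2-yl}ethenyl)-N-methoxy-N,2,2-trimethyl-1,3-dioxolane-4-carboxamide
Product: 13 (4R,5S)-5-(1-{2-[(3S)-3,4-bis(tert-butyldimethylsilyloxy)butyl]-1,3-dioxolan-2-yl}ethenyl)-N-methoxy-N,2,2-trimethyl-1,3-dioxolane-4-carboxamide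
Conditions: PhI(OCOCF3)2, HOCH2CH2OH, NaHCO3, MeCN, 0 °C
Reagents that add atoms: ethane-1,2-diol, OCCO
Why: Oxidative dethioketalisation with in situ ketalisation: the hypervalent iodine reagent activates sulfur and the diol traps the thionium and oxocarbenium ions at C4; sulfur must be removed because a C5 radical β to sulfur would fragment.

Step 9
Reactants: 13 (4R,5S)-5-(1-{2-[(3S)-3,4-bis(tert-butyldimethylsilyloxy)butyl]-1,3-dioxolan-2-yl}ethenyl)-N-methoxy-N,2,2-trimethyl-1,3-dioxolane-4-carboxamide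
Product: 14 1-[(4R,5S)-5-(1-{2-[(3S)-3,4-bis(tert-butyldimethylsilyloxy)butyl]-1,3-dioxolan-2-yl}ethenyl)-2,2-dimethyl-1,3-dioxolan-4-yl]ethanone
Conditions: MeMgBr, THF, −20 → 0 °C; aq. NH4Cl
Reagents that add atoms: methylmagnesium bromide, C[Mg]Br
Why: Weinreb ketone synthesis: one methyl group (C17) adds and the chelated adduct collapses only on work-up to the C8 methyl ketone.

Step 10
Reactants: 14 1-[(4R,5S)-5-(1-{2-[(3S)-3,4-bis(tert-butyldimethylsilyloxy)butyl]-1,3-dioxolan-2-yl}ethenyl)-2,2-dimethyl-1,3-dioxolan-4-yl]ethanone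
Product: 15 1-[(4R,5S)-5-(1-{2-[(3S)-3-(tert-butyldimethylsilyloxy)-4-hydroxybutyl]-1,3-dioxolan-2-yl}ethenyl)-2,2-dimethyl-1,3-dioxolan-4-yl]ethanone
Conditions: HF·pyridine, pyridine, THF, 0 °C → rt
Reagents that add atoms: none
Why: Buffered HF·pyridine cleaves the unhindered primary silyl ether much faster than the secondary one and leaves both ketals intact.

Step 11
Reactants: 15 1-[(4R,5S)-5-(1-{2-[(3S)-3-(tert-butyldimethylsilyloxy)-4-hydroxybutyl]-1,3-dioxolan-2-yl}ethenyl)-2,2-dimethyl-1,3-dioxolan-4-yl]ethanone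
Product: 16 (2S)-4-(2-{1-[(4S,5R)-5-acetyl-2,2-dimethyl-1,3-dioxolan-4-yl]ethenyl}-1,3-dioxolan-2-yl)-2-(tert-butyldimethylsilyloxy)butanal
Conditions: Dess–Martin periodinane, NaHCO3, CH2Cl2, 0 °C → rt
Reagents that add atoms: none
Why: Dess–Martin oxidation of the primary alcohol under buffered conditions gives the α-silyloxy aldehyde without epimerising C1.

Step 12
Reactants: 16 (2S)-4-(2-{1-[(4S,5R)-5-acetyl-2,2-dimethyl-1,3-dioxolan-4-yl]ethenyl}-1,3-dioxolan-2-yl)-2-(tert-butyldimethylsilyloxy)butanal; 17 2-(triphenylphosphoranylidene)propanal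
Product: 18 (2E,4S)-6-(2-{1-[(4S,5R)-5-acetyl-2,2-dimethyl-1,3-dioxolan-4-yl]ethenyl}-1,3-dioxolan-2-yl)-4-(tert-butyldimethylsilyloxy)-2-methylhex-2-enal
Conditions: toluene, 80 °C
Reagents that add atoms: none
Why: Wittig olefination with the stabilised formyl ylide reacts with the aldehyde and not with the methyl ketone, gives the (E)-trisubstituted enal (C9=C10) and is neutral, so C1 is not epimerised.

Step 13
Reactants: 18 (2E,4S)-6-(2-{1-[(4S,5R)-5-acetyl-2,2-dimethyl-1,3-dioxolan-4-yl]ethenyl}-1,3-dioxolan-2-yl)-4-(tert-butyldimethylsilyloxy)-2-methylhex-2-enal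
Product: 21 trans-decalin aldehyde (1α-OTBS; C4 ethylene ketal; 5β-methyl; 6β,7α-O-isopropylidene; 8α-hydroxy-8β-methyl; 9β-methyl-9α-formyl; 10α-H), via tertiary C5 radical 19 (not isolated), via ring A iron enolate 20 (not isolated)
Conditions: Fe(acac)3 (substoichiometric), PhSiH3, EtOH/HOCH2CH2OH, degassed, high dilution, 0 °C → rt
Reagents that add atoms: none
Why: Fe(acac)3 and PhSiH3 in ethanol form an iron hydride that transfers a hydrogen atom to the terminal carbon C19 of the 1,1-disubstituted alkene, the nucleophilic tertiary C5 radical 19 adds to C10 of the enal, and divalent iron reduces the α-formyl radical to the iron enolate 20, which adds to the C8 ketone; the closest known reaction type is the iron-hydride hydrogen-atom-transfer Giese addition terminated by aldol closure (radical–polar crossover polycyclisation). Ring A closes by 6-exo-trig radical addition through a chair in which the C1 silyl ether, the acetonide arm on C5 and the enal arm on C10 are all equatorial, so the C1 stereocentre sets C10 (H α) and C5 (C19 axial, β, trans to H10). Ring B closes by a 6-(enolexo)-exo-trig aldol from the enolate rotamer in which H10 eclipses the C9=C11 bond (least allylic 1,3-strain), and the tether brings C8 to the face that leaves C20 axial (β) and C11 equatorial (α). At C8 the chair should place the methyl group C17 equatorial and the oxygen axial, gauche to the enolate oxygen so that iron can bridge both; this is the least secured element and the aldol is reversible. The step needs hydrogen-atom transfer to the isolated alkene and not to the enal, which the electron-poor, trisubstituted enal and the accessible CH2 terminus should secure, and the trans-acetonide holds C5 and C8 gauche so that ring B can form.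

Step 14
Reactants: 21 trans-decalin aldehyde
Product: 22 C11/C12 epoxide (21 with the formyl group converted to an oxirane; C11 placed as in the target)
Conditions: Me3S+ I−, n-BuLi, THF, −10 °C; then 21, −10 → 0 °C
Reagents that add atoms: trimethylsulfonium iodide, C[S+](C)C.[I-]
Why: Corey–Chaykovsky epoxidation: the sulfonium ylide adds irreversibly to the neopentyl aldehyde, which the lithium alkoxide (or hydrogen bond) of the C8 hydroxyl holds syn to C8; attack comes from the face next to C20 because the face next to C10 is covered by the peri C1 silyl ether, which sets C11.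

Step 15
Reactants: 22 C11/C12 epoxide; 23 3-bromofuran
Product: 25 furan diol (C9 bears CH(OH)CH2(3-furyl) with 11R; 8α-OH and 11-OH free; 1α-OTBS; C4 ketal; 6,7-acetonide), via 3-furyllithium 24 (not isolated)
Conditions: 23, n-BuLi, THF, −78 °C; then 22, BF3·OEt2, −78 °C; aq. NH4Cl
Reagents that add atoms: none
Why: BF3-assisted SN2 opening of the terminal epoxide by 3-furyllithium at the unhindered CH2 (C12) forms C12–C13 and leaves C11 untouched.

Step 16
Reactants: 25 furan diol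
Product: 26 furan triol (1α-OH, 8α-OH, 11-OH; C4 ketal; 6,7-acetonide)
Conditions: TBAF, THF, 0 → 40 °C
Reagents that add atoms: none
Why: Fluoride cleavage of the secondary silyl ether; ketals, furan and free alcohols are stable to TBAF.

Step 17
Reactants: 26 furan triol
Product: 27 1,11-diacetate (1α-OAc; 11-OAc; 8α-OH free; C4 ketal; 6,7-acetonide)
Conditions: Ac2O, DMAP, pyridine, CH2Cl2, rt
Reagents that add atoms: acetic anhydride, CC(=O)OC(C)=O
Why: DMAP-catalysed acetylation of the two secondary alcohols; the tertiary axial C8 hydroxyl is too hindered to react.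

Step 18
Reactants: 27 1,11-diacetate
Product: 28 ketone triol (4-oxo; 6β-OH, 7α-OH, 8α-OH; 1α-OAc; 11-OAc)
Conditions: 1 M HCl, THF, rt
Reagents that add atoms: water, O
Why: Aqueous acid hydrolyses the strained trans-fused acetonide and the crowded C4 ketal in one operation, while acetates and the 3-alkylfuran tolerate dilute acid at room temperature.

Step 19
Reactants: 28 ketone triol
Product: 29 7-O-isobutyrate (4-oxo; 6β-OH and 8α-OH free; 1α-OAc; 11-OAc)
Conditions: (iPrCO)2O, DMAP (cat.), Et3N, CH2Cl2, −20 °C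
Reagents that add atoms: isobutyric anhydride, CC(C)C(=O)OC(=O)C(C)C
Why: Regioselective DMAP-catalysed acylation at O7, the more accessible secondary hydroxyl: O6 is neopentyl to the quaternary C5, gauche to C19 and hydrogen-bonded to the peri C4 carbonyl, and O8 is tertiary.

Step 20
Reactants: 29 7-O-isobutyrate
Product: 30 keto tetraester (4-oxo; 1α-, 6β-, 11-OAc; 7α-O-isobutyryl; 8α-OH free)
Conditions: Ac2O, DMAP, pyridine, 40 °C
Reagents that add atoms: acetic anhydride, CC(=O)OC(C)=O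
Why: Forcing DMAP acetylation of the remaining secondary hydroxyl O6; the tertiary C8 hydroxyl stays free.

Step 21
Reactants: 30 keto tetraester
Product: 31 4(18)-methylene furan (30 with C4=CH2)
Conditions: Zn, CH2Br2, TiCl4, THF (reagent pre-formed at 5 °C); then 30, CH2Cl2, rt; aq. NaHCO3
Reagents that add atoms: dibromomethane, BrCBr
Why: Takai–Lombardo methylenation: the non-basic zinc/titanium methylene reagent converts the hindered C4 ketone to the exocyclic alkene without attacking the four esters or causing retro-aldol cleavage.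

Step 22
Reactants: 31 4(18)-methylene furan
Product: 33 γ-hydroxybutenolide (16-hydroxy-15,16-olide; epimers at C16), via furan endoperoxide 32 (not isolated)
Conditions: O2, visible light, tetraphenylporphyrin (cat.), iPr2NEt, CH2Cl2, −78 °C
Reagents that add atoms: oxygen, O=O
Why: Singlet oxygen adds [4+2] to the furan far faster than it reacts with the hindered exocyclic alkene, and the hindered amine removes the less hindered bridgehead proton at C15 (Kornblum–DeLaMare fragmentation), which puts the carbonyl at C15 and the hemiacetal at C16.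

Step 23
Reactants: 33 γ-hydroxybutenolide
Product: 35 (1S,5S,6S,7R,8S,9R,10R,11R)-1,6,11-triacetoxy-8-hydroxy-7-isobutyryloxycleroda-4(18),13-dien-15,16-olide (CNP0266716.2), via ring-opened hydroxy acid 34 (not isolated)
Conditions: NaBH4, EtOH, 0 °C; then 1 M HCl
Reagents that add atoms: none
Why: NaBH4 reduces the ring-opened aldehyde tautomer of the hemiacetal faster than the acetates at 0 °C, and acidification lactonises the (Z)-γ-hydroxy acid to the butenolide.

**Compound list**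

1 | dimethyl (4R,5R)-2,2-dimethyl-1,3-dioxolane-4,5-dicarboxylate | COC(=O)[C@@H]1OC(C)(C)O[C@H]1C(=O)OC | starting material
2 | (4R,5R)-N4,N5-dimethoxy-N4,N5,2,2-tetramethyl-1,3-dioxolane-4,5-dicarboxamide | CON(C)C(=O)[C@@H]1OC(C)(C)O[C@H]1C(=O)N(C)OC | intermediate
3 | 2-[(4S)-2,2-dimethyl-1,3-dioxolan-4-yl]ethanol | OCC[C@H]1COC(C)(C)O1 | starting material
4 | (4S)-4-(2-iodoethyl)-2,2-dimethyl-1,3-dioxolane | ICC[C@H]1COC(C)(C)O1 | intermediate
5 | 1,3-dithiane | C1CSCSC1 | starting material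
6 | 2-lithio-1,3-dithiane | [Li]C1SCCCS1 | intermediate (not isolated)
7 | 2-{2-[(4S)-2,2-dimethyl-1,3-dioxolan-4-yl]ethyl}-1,3-dithiane | C1CSC(CC[C@H]2COC(C)(C)O2)SC1 | intermediate
8 | (2S)-4-(1,3-dithian-2-yl)butane-1,2-diol | C1CSC(CC[C@H](O)CO)SC1 | intermediate
9 | 2-[(3S)-3,4-bis(tert-butyldimethylsilyloxy)butyl]-1,3-dithiane | C1CSC(CC[C@H](O[Si](C)(C)C(C)(C)C)CO[Si](C)(C)C(C)(C)C)SC1 | intermediate
10 | 2-lithio derivative of 9 | [Li]C1(CC[C@H](O[Si](C)(C)C(C)(C)C)CO[Si](C)(C)C(C)(C)C)SCCCS1 | intermediate (not isolated)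
11 | (4R,5R)-5-({2-[(3S)-3,4-bis(tert-butyldimethylsilyloxy)butyl]-1,3-dithian-2-yl}carbonyl)-N-methoxy-N,2,2-trimethyl-1,3-dioxolane-4-carboxamide | O=C(C1(CC[C@H](O[Si](C)(C)C(C)(C)C)CO[Si](C)(C)C(C)(C)C)SCCCS1)[C@@H]2OC(C)(C)O[C@H]2C(=O)N(C)OC | intermediate
12 | (4R,5S)-5-(1-{2-[(3S)-3,4-bis(tert-butyldimethylsilyloxy)butyl]-1,3-dithian-2-yl}ethenyl)-N-methoxy-N,2,2-trimethyl-1,3-dioxolane-4-carboxamide | C=C(C1(CC[C@H](O[Si](C)(C)C(C)(C)C)CO[Si](C)(C)C(C)(C)C)SCCCS1)[C@@H]2OC(C)(C)O[C@H]2C(=O)N(C)OC | intermediate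
13 | (4R,5S)-5-(1-{2-[(3S)-3,4-bis(tert-butyldimethylsilyloxy)butyl]-1,3-dioxolan-2-yl}ethenyl)-N-methoxy-N,2,2-trimethyl-1,3-dioxolane-4-carboxamide | C=C(C1(CC[C@H](O[Si](C)(C)C(C)(C)C)CO[Si](C)(C)C(C)(C)C)OCCO1)[C@@H]2OC(C)(C)O[C@H]2C(=O)N(C)OC | intermediate
14 | 1-[(4R,5S)-5-(1-{2-[(3S)-3,4-bis(tert-butyldimethylsilyloxy)butyl]-1,3-dioxolan-2-yl}ethenyl)-2,2-dimethyl-1,3-dioxolan-4-yl]ethanone | C=C(C1(CC[C@H](O[Si](C)(C)C(C)(C)C)CO[Si](C)(C)C(C)(C)C)OCCO1)[C@@H]2OC(C)(C)O[C@H]2C(C)=O | intermediate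
15 | 1-[(4R,5S)-5-(1-{2-[(3S)-3-(tert-butyldimethylsilyloxy)-4-hydroxybutyl]-1,3-dioxolan-2-yl}ethenyl)-2,2-dimethyl-1,3-dioxolan-4-yl]ethanone | C=C(C1(CC[C@H](O[Si](C)(C)C(C)(C)C)CO)OCCO1)[C@@H]2OC(C)(C)O[C@H]2C(C)=O | intermediate
16 | (2S)-4-(2-{1-[(4S,5R)-5-acetyl-2,2-dimethyl-1,3-dioxolan-4-yl]ethenyl}-1,3-dioxolan-2-yl)-2-(tert-butyldimethylsilyloxy)butanal | C=C(C1(CC[C@H](O[Si](C)(C)C(C)(C)C)C=O)OCCO1)[C@@H]2OC(C)(C)O[C@H]2C(C)=O | intermediate
17 | 2-(triphenylphosphoranylidene)propanal | CC(C=O)=P(c1ccccc1)(c1ccccc1)c1ccccc1 | starting material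
18 | (2E,4S)-6-(2-{1-[(4S,5R)-5-acetyl-2,2-dimethyl-1,3-dioxolan-4-yl]ethenyl}-1,3-dioxolan-2-yl)-4-(tert-butyldimethylsilyloxy)-2-methylhex-2-enal (key-step precursor) | C=C(C1(OCCO1)CC[C@H](O[Si](C)(C)C(C)(C)C)/C=C(\C)C=O)[C@@H]2OC(C)(C)O[C@H]2C(C)=O | intermediate
19 | tertiary C5 radical formed from 18 by hydrogen-atom transfer to C19 | C[C](C1(OCCO1)CC[C@H](O[Si](C)(C)C(C)(C)C)/C=C(\C)C=O)[C@@H]2OC(C)(C)O[C@H]2C(C)=O | intermediate (not isolated)
20 | ring A iron enolate at C9 (iron-bound in the flask, drawn as the anion) | C12(OCCO1)CC[C@H](O[Si](C)(C)C(C)(C)C)[C@@H](C(C)=C[O-])[C@]2(C)[C@@H]3OC(C)(C)O[C@H]3C(C)=O | intermediate (not isolated)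
21 | trans-decalin aldehyde: 1α-OTBS, C4 ethylene ketal, 5β-methyl, 6β,7α-O-isopropylidene, 8α-hydroxy-8β-methyl, 9β-methyl-9α-formyl, 10α-H (key-step product) | C12(OCCO1)CC[C@H](O[Si](C)(C)C(C)(C)C)[C@@H]3[C@]2(C)[C@@H]4OC(C)(C)O[C@H]4[C@@](C)(O)[C@@]3(C)C=O | intermediate
22 | C11/C12 epoxide of 21 (oxirane on C9, C11 placed as in the target) | C12(OCCO1)CC[C@H](O[Si](C)(C)C(C)(C)C)[C@@H]3[C@]2(C)[C@@H]4OC(C)(C)O[C@H]4[C@@](C)(O)[C@@]3(C)[C@H]5CO5 | intermediate
23 | 3-bromofuran | Brc1ccoc1 | starting material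
24 | 3-furyllithium | [Li]c1ccoc1 | intermediate (not isolated)
25 | furan diol: (11R)-11-hydroxy-12-(3-furyl), 8α-OH, 1α-OTBS, C4 ketal, 6,7-acetonide | C12(OCCO1)CC[C@H](O[Si](C)(C)C(C)(C)C)[C@@H]3[C@]2(C)[C@@H]4OC(C)(C)O[C@H]4[C@@](C)(O)[C@@]3(C)[C@@H](Cc5ccoc5)O | intermediate
26 | furan triol: 1α-OH, 8α-OH, 11-OH, C4 ketal, 6,7-acetonide | C12(OCCO1)CC[C@H](O)[C@@H]3[C@]2(C)[C@@H]4OC(C)(C)O[C@H]4[C@@](C)(O)[C@@]3(C)[C@@H](Cc5ccoc5)O | intermediate
27 | 1,11-diacetate: 1α-OAc, 11-OAc, 8α-OH, C4 ketal, 6,7-acetonide | C12(OCCO1)CC[C@H](OC(C)=O)[C@@H]3[C@]2(C)[C@@H]4OC(C)(C)O[C@H]4[C@@](C)(O)[C@@]3(C)[C@@H](Cc5ccoc5)OC(C)=O | intermediate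
28 | ketone triol: 4-oxo, 6β-OH, 7α-OH, 8α-OH, 1α-OAc, 11-OAc | O=C1CC[C@H](OC(C)=O)[C@@H]2[C@]1(C)[C@H](O)[C@@H](O)[C@@](C)(O)[C@@]2(C)[C@@H](Cc3ccoc3)OC(C)=O | intermediate
29 | 7-O-isobutyrate of 28 | O=C1CC[C@H](OC(C)=O)[C@@H]2[C@]1(C)[C@H](O)[C@@H](OC(=O)C(C)C)[C@@](C)(O)[C@@]2(C)[C@@H](Cc3ccoc3)OC(C)=O | intermediate
30 | keto tetraester: 4-oxo, 1α,6β,11-triacetate, 7α-isobutyrate, 8α-OH | O=C1CC[C@H](OC(C)=O)[C@@H]2[C@]1(C)[C@H](OC(C)=O)[C@@H](OC(=O)C(C)C)[C@@](C)(O)[C@@]2(C)[C@@H](Cc3ccoc3)OC(C)=O | intermediate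
31 | 4(18)-methylene furan: 30 with C4=CH2 | C=C1CC[C@H](OC(C)=O)[C@@H]2[C@]1(C)[C@H](OC(C)=O)[C@@H](OC(=O)C(C)C)[C@@](C)(O)[C@@]2(C)[C@@H](Cc3ccoc3)OC(C)=O | intermediate
32 | furan 2,5-endoperoxide of 31 | C=C1CC[C@H](OC(C)=O)[C@@H]2[C@]1(C)[C@H](OC(C)=O)[C@@H](OC(=O)C(C)C)[C@@](C)(O)[C@@]2(C)[C@@H](CC3=CC4OOC3O4)OC(C)=O | intermediate (not isolated)
33 | γ-hydroxybutenolide (16-hydroxy-15,16-olide, epimers at C16) | C=C1CC[C@H](OC(C)=O)[C@@H]2[C@]1(C)[C@H](OC(C)=O)[C@@H](OC(=O)C(C)C)[C@@](C)(O)[C@@]2(C)[C@@H](CC3=CC(=O)OC3O)OC(C)=O | intermediate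
34 | ring-opened (Z)-16-hydroxy-13-en-15-oic acid | C=C1CC[C@H](OC(C)=O)[C@@H]2[C@]1(C)[C@H](OC(C)=O)[C@@H](OC(=O)C(C)C)[C@@](C)(O)[C@@]2(C)[C@@H](C/C(CO)=C/C(O)=O)OC(C)=O | intermediate (not isolated)
35 | (1S,5S,6S,7R,8S,9R,10R,11R)-1,6,11-triacetoxy-8-hydroxy-7-isobutyryloxycleroda-4(18),13-dien-15,16-olide (CNP0266716.2) | C=C1CC[C@H](OC(C)=O)[C@@H]2[C@]1(C)[C@H](OC(C)=O)[C@@H](OC(=O)C(C)C)[C@@](C)(O)[C@@]2(C)[C@@H](CC1=CC(=O)OC1)OC(C)=O | target

**Step count and risks**

Total steps: 23. Longest linear sequence: 22 steps (steps 2–23, from compound 3); step 1 is a one-step branch that supplies 2.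

The three steps most likely to fail:

1. Step 13 (key step). The aldol that closes ring B may add to the C8 carbonyl with the methyl group axial, giving the C8 epimer, or the iron enolate may be protonated by ethanol before it closes. Fallback, from 18 back to 21: the crude product of the iron-hydride reaction, expected then to be the monocyclic keto aldehyde F1 and/or the C8-epimeric aldol F2, would be treated with DBU in toluene (or catalytic KOtBu in t-BuOH/THF). Retro-aldol and aldol through the ring-opened enolate 20 puts ring B under thermodynamic control, where the isomer with C17 equatorial and C20 axial (21) should be favoured. This replaces kinetic closure inside the cascade by a separate base-mediated intramolecular aldol equilibration.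

2. Step 14. The ylide may add with poor facial selectivity at C11, or the basic conditions may open ring B by retro-aldol before addition. Fallback, from 21 back to 22: magnesium-chelate-controlled addition of (isopropoxydimethylsilyl)methylmagnesium chloride (THF, −78 °C), in which the magnesium alkoxide of O8 fixes the aldehyde, should give the β-hydroxy silane F3. Tamao–Fleming oxidation (H2O2, KF, KHCO3, THF/MeOH) would give the 8,11,12-triol F4; selective tosylation of the primary hydroxyl (TsCl, Et3N, Bu2SnO cat.) the tosylate F5; and K2CO3 in MeOH closes the epoxide 22 with C11 untouched.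

3. Step 19. Acyl transfer may not discriminate between O6 and O7, giving the wrong mono-ester or the bis-ester. Fallback, from 28 back to 30: phenylboronic acid (toluene, azeotropic removal of water) should bind the cis 7α,8α-diol as the cyclic boronate F6 and leave O6 as the only free hydroxyl. Acetylation (Ac2O, DMAP, pyridine) would give the boronate 6-acetate F7; exchange with pinacol frees the 6-acetate 7,8-diol F8; and isobutyric anhydride/DMAP then acylates O7, the only secondary hydroxyl left, to give 30.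

**Further compounds**

F1 | step 13 | monocyclic keto aldehyde (ring A closed, enolate protonated at C9, C9 epimers) | C12(OCCO1)CC[C@H](O[Si](C)(C)C(C)(C)C)[C@@H](C(C)C=O)[C@]2(C)[C@@H]3OC(C)(C)O[C@H]3C(C)=O
F2 | step 13 | C8 epimer of 21 (8β-hydroxy-8α-methyl) | C12(OCCO1)CC[C@H](O[Si](C)(C)C(C)(C)C)[C@@H]3[C@]2(C)[C@@H]4OC(C)(C)O[C@H]4[C@](C)(O)[C@@]3(C)C=O
F3 | step 14 | β-hydroxy silane (C11 carbinol bearing CH2SiMe2(OiPr)) | C12(OCCO1)CC[C@H](O[Si](C)(C)C(C)(C)C)[C@@H]3[C@]2(C)[C@@H]4OC(C)(C)O[C@H]4[C@@](C)(O)[C@@]3(C)[C@@H](C[Si](C)(C)OC(C)C)O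
F4 | step 14 | 8,11,12-triol | C12(OCCO1)CC[C@H](O[Si](C)(C)C(C)(C)C)[C@@H]3[C@]2(C)[C@@H]4OC(C)(C)O[C@H]4[C@@](C)(O)[C@@]3(C)[C@@H](CO)O
F5 | step 14 | 12-O-tosylate of F4 | C12(OCCO1)CC[C@H](O[Si](C)(C)C(C)(C)C)[C@@H]3[C@]2(C)[C@@H]4OC(C)(C)O[C@H]4[C@@](C)(O)[C@@]3(C)[C@@H](COS(=O)(=O)c5ccc(C)cc5)O
F6 | step 19 | 7,8-O-phenylboronate of 28 | O=C1CC[C@H](OC(C)=O)[C@@H]2[C@]1(C)[C@H](O)[C@H]4OB(c5ccccc5)O[C@@]4(C)[C@@]2(C)[C@@H](Cc3ccoc3)OC(C)=O
F7 | step 19 | 6-O-acetate of F6 | O=C1CC[C@H](OC(C)=O)[C@@H]2[C@]1(C)[C@H](OC(C)=O)[C@H]4OB(c5ccccc5)O[C@@]4(C)[C@@]2(C)[C@@H](Cc3ccoc3)OC(C)=O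
F8 | step 19 | 1,6,11-triacetate 7,8-diol (4-oxo) | O=C1CC[C@H](OC(C)=O)[C@@H]2[C@]1(C)[C@H](OC(C)=O)[C@@H](O)[C@@](C)(O)[C@@]2(C)[C@@H](Cc3ccoc3)OC(C)=O
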